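The route rests on cutting ring A (the 2‑pyrroline N4–C3=C2–C1–C9a; stemoninine locants, listed below) into the amide unit C9a–N4–C3(=O) and a two‑carbon piece C1–C2. The key step exploits that the enamine carbon C3 is a masked amide carbonyl and that the α‑amino methine C9a is a masked α‑amino acid carbon. Photoredox decarboxylation of the N‑acyl azepane‑2‑carboxylic acid 23 gives the C9a radical, which adds to vinyltriphenylphosphonium bromide (C9a–C1). The ylide formed by radical–polar crossover then olefinates the amide carbonyl (C2=C3). The precursor has no ring A: it is a spiro‑fused furo‑azepane amino acid, N‑acylated with the intact methyl‑lactone acid.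

Key step: step 12

Remarks
- Locants: ring A = N4, C3, C2, C1, C9a; ring B (azepane) = N4, C5, C6, C7, C8, C9, C9a; ring C (oxolane) = C8, C9, C10 (ethyl), C11, O; ring D (spiro lactone) = C11, C12 (OH), C13 (CH3), C14 (C=O), O; ring E (lactone on C3) = C18, C19, C20 (CH3), C21 (C=O), O. Target: 8R, 9R, 9aS, 10S, 11R, 12R, 13R, 18S, 20S.
- The α‑amino carbon that becomes C9a is formed without control in step 3 and is carried as a mixture of epimers in 7–10, 13–19 and 23 (their SMILES leave it open), because step 12 planarises it.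
- (2S,4S)‑4‑Methylglutamic acid and 4‑chlorobutanal are taken as catalogue compounds.

Step 1
Reactants: 1 4‑chlorobutanal; 2 methyl propiolate
Product: 3 methyl (R)‑7‑chloro‑4‑hydroxyhept‑2‑ynoate
Conditions: (S,S)‑ProPhenol (10 mol%), Me2Zn (2.5 equiv), Ph3PO (20 mol%), toluene, 0 °C; aq. NH4Cl
Reagents that add atoms: none
Why: Zinc–ProPhenol‑catalysed asymmetric alkynylation of an aliphatic aldehyde by the alkynylzinc species formed from 2 and Me2Zn; the ligand enantiomer is the one expected to deliver the R carbinol (later C8).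

Step 2
Reactants: 3 methyl (R)‑7‑chloro‑4‑hydroxyhept‑2‑ynoate
Product: 5 (R)‑5‑(3‑chloropropyl)furan‑2(5H)‑one, via Z‑hydroxy enoate 4 (not isolated)
Conditions: H2 (1 atm), Pd/CaCO3 poisoned with Pb(OAc)2, quinoline, EtOAc, 20 °C; then PPTS (cat.), CH2Cl2, 20 °C
Reagents that add atoms: none
Why: cis‑Selective semihydrogenation of the ynoate gives the Z‑γ‑hydroxy enoate, which lactonises to the butenolide without touching the carbinol centre or the alkyl chloride.

Step 3
Reactants: 5 (R)‑5‑(3‑chloropropyl)furan‑2(5H)‑one; 6 tert‑butyl N‑(diphenylmethylidene)glycinate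
Product: 9 tert‑butyl 2‑[(tert‑butoxycarbonyl)amino]‑2‑[(2R,3R)‑2‑(3‑chloropropyl)‑5‑oxooxolan‑3‑yl]acetate, via Michael adduct 7 (not isolated), via amino lactone 8 (not isolated)
Conditions: LiN(iPr)2 (1.05 equiv), THF, −78 °C, 6 then 5; 1 M HCl, THF, 20 °C; then NaHCO3, Boc2O, 20 °C
Reagents that add atoms: di‑tert‑butyl dicarbonate, CC(C)(C)OC(=O)OC(=O)OC(C)(C)C
Why: Michael addition of the soft lithium enolate of the glycine Schiff base to the butenolide should occur anti to the C8 side chain and set C9 (R); Schiff‑base hydrolysis and Boc protection then give a carbamate N–H that shields the adjacent C–H from later bases, and the free amine should not lactamise because its tetrahedral intermediate would be bridged.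

Step 4
Reactants: 9 tert‑butyl 2‑[(tert‑butoxycarbonyl)amino]‑2‑[(2R,3R)‑2‑(3‑chloropropyl)‑5‑oxooxolan‑3‑yl]acetate
Product: 10 tert‑butyl 2‑[(tert‑butoxycarbonyl)amino]‑2‑[(2R,3R,4S)‑2‑(3‑chloropropyl)‑4‑ethyl‑5‑oxooxolan‑3‑yl]acetate
Conditions: LiN(iPr)2 (2.2 equiv), THF, −78 °C; EtI (5 equiv), DMPU, −78 → −40 °C; AcOH
Reagents that add atoms: iodoethane, CCI
Why: Lactone enolate alkylation (the carbamate is deprotonated first and is a spectator) should occur anti to the C9 substituent, setting C10 (S) and completing the all‑trans lactone.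

Step 5
Reactants: 2 methyl propiolate; 11 benzyl alcohol
Product: 12 methyl (E)‑3‑(benzyloxy)prop‑2‑enoate
Conditions: DABCO (10 mol%), CH2Cl2, 0 → 20 °C
Reagents that add atoms: none
Why: Amine‑catalysed oxa‑Michael addition of an alcohol to a propiolate gives the E‑β‑alkoxyacrylate.

Step 6
Reactants: 10 tert‑butyl 2‑[(tert‑butoxycarbonyl)amino]‑2‑[(2R,3R,4S)‑2‑(3‑chloropropyl)‑4‑ethyl‑5‑oxooxolan‑3‑yl]acetate; 12 methyl (E)‑3‑(benzyloxy)prop‑2‑enoate
Product: 14 tert‑butyl 2‑[(5R,7R,8R,9S)‑4‑(benzyloxy)‑7‑(3‑chloropropyl)‑9‑ethyl‑2‑oxo‑1,6‑dioxaspiro[4.4]non‑3‑en‑8‑yl]‑2‑[(tert‑butoxycarbonyl)amino]acetate, via hemiketal adduct 13 (not isolated)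
Conditions: 12 (3.2 equiv), LiN(iPr)2 (3.2 equiv), THF, −95 °C; then 10, −95 → −20 °C; AcOH
Reagents that add atoms: none
Why: Ester‑directed β‑lithiation of the alkoxyacrylate gives a vinyllithium that should add to the lactone carbonyl anti to the α‑ethyl group; the hemiketal alkoxide, cis to the ester, lactonises to the spiro tetronate (ring D), and the C11 configuration (C12 trans to ethyl) is also the one expected if the spiroketal equilibrates.

Step 7
Reactants: 14 tert‑butyl 2‑[(5R,7R,8R,9S)‑4‑(benzyloxy)‑7‑(3‑chloropropyl)‑9‑ethyl‑2‑oxo‑1,6‑dioxaspiro[4.4]non‑3‑en‑8‑yl]‑2‑[(tert‑butoxycarbonyl)amino]acetate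
Product: 16 tert‑butyl 2‑[(tert‑butoxycarbonyl)amino]‑2‑[(4R,5R,7R,8R,9S)‑7‑(3‑chloropropyl)‑9‑ethyl‑4‑hydroxy‑2‑oxo‑1,6‑dioxaspiro[4.4]nonan‑8‑yl]acetate, via tetronic acid 15 (not isolated)
Conditions: H2 (1 atm), Pd/C, EtOAc, 20 °C; then Rh/Al2O3, H2 (4 atm), EtOAc/AcOH, 20 °C
Reagents that add atoms: none
Why: Hydrogenolysis of the vinylogous benzyl ester gives the tetronic acid, and heterogeneous hydrogenation of its enol double bond should deliver hydrogen to C12 from the face of the ring‑C oxygen, away from C10 and the C9 substituent, setting C12 (R).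

Step 8
Reactants: 16 tert‑butyl 2‑[(tert‑butoxycarbonyl)amino]‑2‑[(4R,5R,7R,8R,9S)‑7‑(3‑chloropropyl)‑9‑ethyl‑4‑hydroxy‑2‑oxo‑1,6‑dioxaspiro[4.4]nonan‑8‑yl]acetate
Product: 17 tert‑butyl 2‑[(tert‑butoxycarbonyl)amino]‑2‑[(3R,4R,5R,7R,8R,9S)‑7‑(3‑chloropropyl)‑9‑ethyl‑4‑hydroxy‑3‑methyl‑2‑oxo‑1,6‑dioxaspiro[4.4]nonan‑8‑yl]acetate
Conditions: LiN(iPr)2 (3.3 equiv), THF, −78 → −40 °C; MeI (1.5 equiv), DMPU, −78 → −40 °C; AcOH
Reagents that add atoms: iodomethane, CI
Why: Fráter–Seebach alkylation of the β‑alkoxide lactone enolate (the carbamate anion is a spectator and protects the α‑amino C–H) should place the methyl group trans to the C12 oxygen, setting C13 (R).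

Step 9
Reactants: 17 tert‑butyl 2‑[(tert‑butoxycarbonyl)amino]‑2‑[(3R,4R,5R,7R,8R,9S)‑7‑(3‑chloropropyl)‑9‑ethyl‑4‑hydroxy‑3‑methyl‑2‑oxo‑1,6‑dioxaspiro[4.4]nonan‑8‑yl]acetate
Product: 19 (2R,3S,3aR,8aR,3'R,4'R)‑3‑ethyl‑3'‑hydroxy‑4'‑methyl‑5'‑oxooctahydro‑2H‑spiro[furo[3,2‑c]azepine‑2,2'‑oxolane]‑4‑carboxylic acid, via chloropropyl amino acid 18 (not isolated)
Conditions: TFA/CH2Cl2 (1:3), 0 → 20 °C; evaporate; then NaI (0.2 equiv), iPr2NEt (5 equiv), MeCN (0.005 M), 70 °C
Reagents that add atoms: none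
Why: Acidolysis removes the Boc group and the tert‑butyl ester, and the primary amine then displaces the primary halide (iodide formed in situ by Finkelstein exchange) in a 7‑exo‑tet N‑alkylation that closes ring B.

Step 10
Reactants: 20 (2S,4S)‑4‑methylglutamic acid
Product: 21 (2S,4S)‑4‑methyl‑5‑oxooxolane‑2‑carboxylic acid
Conditions: NaNO2, 1 M aq. HCl, 0 → 20 °C
Reagents that add atoms: none
Why: Diazotisation of the α‑amino acid with carboxylate participation (double inversion, net retention) gives the γ‑lactone acid with both ring‑E stereocentres unchanged, the methyl and carboxyl groups cis.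

Step 11
Reactants: 19 (2R,3S,3aR,8aR,3'R,4'R)‑3‑ethyl‑3'‑hydroxy‑4'‑methyl‑5'‑oxooctahydro‑2H‑spiro[furo[3,2‑c]azepine‑2,2'‑oxolane]‑4‑carboxylic acid; 21 (2S,4S)‑4‑methyl‑5‑oxooxolane‑2‑carboxylic acid
Product: 23 5‑[(2S,4S)‑4‑methyl‑5‑oxooxolane‑2‑carbonyl] derivative of 19 (N‑acyl azepane‑2‑carboxylic acid), via acid chloride 22 (not isolated)
Conditions: 21, (COCl)2, DMF (cat.), CH2Cl2, 0 → 20 °C, evaporate; then 19, NaHCO3, THF/H2O (1:1), 0 °C; acidify to pH 3
Reagents that add atoms: none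
Why: Schotten–Baumann N‑acylation of the secondary amino acid by the acid chloride; in aqueous bicarbonate the secondary C12 alcohol should not be acylated and the α‑oxy acyl centre C18 should not epimerise.

Step 12
Reactants: 23 N‑acyl azepane‑2‑carboxylic acid; 24 vinyltriphenylphosphonium bromide
Product: 26 target (8R,9R,9aS,10S,11R,12R,13R,18S,20S), via phosphorus ylide 25 (not isolated)
Conditions: Cs2CO3 (1.1 equiv), [Ir(dF(CF3)ppy)2(dtbbpy)]PF6 (2 mol%), 24 (1.5 equiv), degassed dry DMSO, blue LED (450 nm), 20 °C; then dark, 60 °C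
Reagents that add atoms: none
Why: Proposed new method: the caesium carboxylate of 23 is oxidised by the photoexcited trivalent iridium complex and loses CO2 to give the planar α‑amido radical at C9a, which adds to the electron‑poor alkene of 24 (new C9a–C1 bond); the α‑phosphonio radical is reduced by the divalent iridium state to the non‑stabilised ylide 25 (Cs2CO3 in DMSO should regenerate it if it is protonated), whose carbanion C2 attacks the amide carbonyl C3 in an intramolecular Wittig olefination (new C2=C3 bond, loss of Ph3PO). The closest known reaction types are the photoredox radical–polar crossover of carboxylic acids with vinylphosphonium salts followed by intermolecular Wittig olefination of aldehydes, the Schweizer annulation (Michael addition to vinyltriphenylphosphonium bromide, then intramolecular Wittig) and the intramolecular Wittig olefination of amide carbonyls used in indole synthesis. Ring A (N4–C3=C2–C1–C9a) is closed 5‑exo‑trig at the amide carbonyl. The only new stereocentre, C9a, is set in the radical addition: the trans‑fused oxolane holds the C9–C10 bond pseudo‑equatorial, and A(1,3) strain with the N‑acyl group together with torsional preference should favour pseudo‑axial bond formation, so that C1 ends cis to C10 (9aS). The step needs chemoselective oxidation of the carboxylate, secured because no enamine exists while the light is on (irradiation at 20 °C, Wittig closure afterwards in the dark), and attack of the ylide on the amide carbonyl and not on a lactone carbonyl, secured by ring size (five‑membered against eight‑membered or larger) and by the α‑oxygen at C18 that activates the amide.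

Compound list
1 | 4‑chlorobutanal | ClCCCC=O | starting material
2 | methyl propiolate | C#CC(=O)OC | starting material
3 | methyl (R)‑7‑chloro‑4‑hydroxyhept‑2‑ynoate | COC(=O)C#C[C@H](O)CCCCl | intermediate
4 | methyl (2Z,4R)‑7‑chloro‑4‑hydroxyhept‑2‑enoate | COC(=O)/C=C\[C@H](O)CCCCl | intermediate (not isolated)
5 | (R)‑5‑(3‑chloropropyl)furan‑2(5H)‑one | O=C1C=C[C@@H](CCCCl)O1 | intermediate
6 | tert‑butyl N‑(diphenylmethylidene)glycinate | CC(C)(C)OC(=O)CN=C(c1ccccc1)c1ccccc1 | starting material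
7 | tert‑butyl 2‑[(2R,3R)‑2‑(3‑chloropropyl)‑5‑oxooxolan‑3‑yl]‑2‑[(diphenylmethylidene)amino]acetate (α‑amino carbon epimers) | O=C1C[C@H](C(N=C(c2ccccc2)c2ccccc2)C(=O)OC(C)(C)C)[C@@H](CCCCl)O1 | intermediate (not isolated)
8 | tert‑butyl 2‑amino‑2‑[(2R,3R)‑2‑(3‑chloropropyl)‑5‑oxooxolan‑3‑yl]acetate | O=C1C[C@H](C(N)C(=O)OC(C)(C)C)[C@@H](CCCCl)O1 | intermediate (not isolated)
9 | tert‑butyl 2‑[(tert‑butoxycarbonyl)amino]‑2‑[(2R,3R)‑2‑(3‑chloropropyl)‑5‑oxooxolan‑3‑yl]acetate | O=C1C[C@H](C(NC(=O)OC(C)(C)C)C(=O)OC(C)(C)C)[C@@H](CCCCl)O1 | intermediate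
10 | tert‑butyl 2‑[(tert‑butoxycarbonyl)amino]‑2‑[(2R,3R,4S)‑2‑(3‑chloropropyl)‑4‑ethyl‑5‑oxooxolan‑3‑yl]acetate | CC[C@H]1[C@H](C(NC(=O)OC(C)(C)C)C(=O)OC(C)(C)C)[C@@H](CCCCl)OC1=O | intermediate
11 | benzyl alcohol | OCc1ccccc1 | starting material
12 | methyl (E)‑3‑(benzyloxy)prop‑2‑enoate | COC(=O)/C=C/OCc1ccccc1 | intermediate
13 | methyl (E)‑3‑(benzyloxy)‑3‑[(2S,3S,4R,5R)‑2‑hydroxyoxolan‑2‑yl]prop‑2‑enoate carrying the 3‑ethyl, 4‑[CH(NHBoc)CO2tBu] and 5‑(3‑chloropropyl) groups of 10 (hemiketal adduct) | CC[C@H]1[C@H](C(NC(=O)OC(C)(C)C)C(=O)OC(C)(C)C)[C@@H](CCCCl)O[C@]1(O)/C(OCc1ccccc1)=C\C(=O)OC | intermediate (not isolated)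
14 | tert‑butyl 2‑[(5R,7R,8R,9S)‑4‑(benzyloxy)‑7‑(3‑chloropropyl)‑9‑ethyl‑2‑oxo‑1,6‑dioxaspiro[4.4]non‑3‑en‑8‑yl]‑2‑[(tert‑butoxycarbonyl)amino]acetate | CC[C@H]1[C@H](C(NC(=O)OC(C)(C)C)C(=O)OC(C)(C)C)[C@@H](CCCCl)O[C@@]12OC(=O)C=C2OCc1ccccc1 | intermediate
15 | tert‑butyl 2‑[(tert‑butoxycarbonyl)amino]‑2‑[(5R,7R,8R,9S)‑7‑(3‑chloropropyl)‑9‑ethyl‑4‑hydroxy‑2‑oxo‑1,6‑dioxaspiro[4.4]non‑3‑en‑8‑yl]acetate (tetronic acid) | CC[C@H]1[C@H](C(NC(=O)OC(C)(C)C)C(=O)OC(C)(C)C)[C@@H](CCCCl)O[C@@]12OC(=O)C=C2O | intermediate (not isolated)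
16 | tert‑butyl 2‑[(tert‑butoxycarbonyl)amino]‑2‑[(4R,5R,7R,8R,9S)‑7‑(3‑chloropropyl)‑9‑ethyl‑4‑hydroxy‑2‑oxo‑1,6‑dioxaspiro[4.4]nonan‑8‑yl]acetate | CC[C@H]1[C@H](C(NC(=O)OC(C)(C)C)C(=O)OC(C)(C)C)[C@@H](CCCCl)O[C@@]12OC(=O)C[C@H]2O | intermediate
17 | tert‑butyl 2‑[(tert‑butoxycarbonyl)amino]‑2‑[(3R,4R,5R,7R,8R,9S)‑7‑(3‑chloropropyl)‑9‑ethyl‑4‑hydroxy‑3‑methyl‑2‑oxo‑1,6‑dioxaspiro[4.4]nonan‑8‑yl]acetate | CC[C@H]1[C@H](C(NC(=O)OC(C)(C)C)C(=O)OC(C)(C)C)[C@@H](CCCCl)O[C@@]12OC(=O)[C@H](C)[C@H]2O | intermediate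
18 | 2‑amino‑2‑[(3R,4R,5R,7R,8R,9S)‑7‑(3‑chloropropyl)‑9‑ethyl‑4‑hydroxy‑3‑methyl‑2‑oxo‑1,6‑dioxaspiro[4.4]nonan‑8‑yl]acetic acid | CC[C@H]1[C@H](C(N)C(=O)O)[C@@H](CCCCl)O[C@@]12OC(=O)[C@H](C)[C@H]2O | intermediate (not isolated)
19 | (2R,3S,3aR,8aR,3'R,4'R)‑3‑ethyl‑3'‑hydroxy‑4'‑methyl‑5'‑oxooctahydro‑2H‑spiro[furo[3,2‑c]azepine‑2,2'‑oxolane]‑4‑carboxylic acid | CC[C@H]1[C@H]2[C@@H](CCCNC2C(=O)O)O[C@@]12OC(=O)[C@H](C)[C@H]2O | intermediate
20 | (2S,4S)‑4‑methylglutamic acid | N[C@@H](C[C@H](C)C(=O)O)C(=O)O | starting material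
21 | (2S,4S)‑4‑methyl‑5‑oxooxolane‑2‑carboxylic acid | OC(=O)[C@@H]1C[C@H](C)C(=O)O1 | intermediate
22 | (2S,4S)‑4‑methyl‑5‑oxooxolane‑2‑carbonyl chloride | ClC(=O)[C@@H]1C[C@H](C)C(=O)O1 | intermediate (not isolated)
23 | 5‑[(2S,4S)‑4‑methyl‑5‑oxooxolane‑2‑carbonyl] derivative of 19 (N‑acyl azepane‑2‑carboxylic acid) | CC[C@H]1[C@H]2[C@@H](CCCN(C(=O)[C@@H]3C[C@H](C)C(=O)O3)C2C(=O)O)O[C@@]12OC(=O)[C@H](C)[C@H]2O | intermediate
24 | vinyltriphenylphosphonium bromide | C=C[P+](c1ccccc1)(c1ccccc1)c1ccccc1.[Br-] | starting material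
25 | 9aS ylide: the N‑acyl azepane of 23 with CH2–CH=PPh3 on C9a in place of CO2H | CC[C@H]1[C@H]2[C@@H](CCCN(C(=O)[C@@H]3C[C@H](C)C(=O)O3)[C@H]2CC=P(c4ccccc4)(c4ccccc4)c4ccccc4)O[C@@]12OC(=O)[C@H](C)[C@H]2O | intermediate (not isolated)
26 | target: pyrrolo[1,2‑a]azepine with the C2=C3 enamine, C3 lactone E, oxolane ring C and spiro hydroxy‑methyl lactone D (8R,9R,9aS,10S,11R,12R,13R,18S,20S) | CC[C@H]1[C@H]2[C@@H](CCCN3C([C@@H]4C[C@H](C)C(=O)O4)=CC[C@@H]23)O[C@@]12OC(=O)[C@H](C)[C@H]2O | target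

Total step count: 12. Longest linear sequence: 10 steps (1, 2, 3, 4, 6, 7, 8, 9, 11, 12).

Steps most likely to fail

1. Step 12 (Proposed new method). The ylide may be quenched by proton transfer before it reaches the amide carbonyl, the amide carbonyl may be too unreactive for olefination, the radical addition may show poor facial selectivity at C9a, or the enamine may be oxidised under irradiation. Fallback (known chemistry, from 23, returning at 25 and so at 26): oxidative decarboxylation of 23 with PhI(OAc)2 and I2 in MeOH/CH2Cl2 should give the N‑acyl N,O‑acetal F1. BF3·OEt2 and (vinyloxy)trimethylsilane at −78 °C should then give the 9a‑(2‑oxoethyl) amide F2 by axial attack on the N‑acyliminium ion. NaBH4 at 0 °C should give the primary alcohol F3, and I2, PPh3 and imidazole the primary iodide F4. PPh3 in MeCN at 80 °C should give the phosphonium iodide F5. KN(SiMe3)2 (1 equiv) in THF, −78 → 60 °C, should deprotonate the phosphonium salt selectively to ylide 25, which closes to 26 by the intramolecular Wittig olefination of the amide carbonyl.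

2. Step 6. The hindered lactone may be enolised instead of attacked, the β‑lithioacrylate may decompose before addition, or the spiro centre may form with poor control. Fallback (from 10, returning at 14): lithium methyl propiolate (from 2 and LiN(SiMe3)2, THF, −78 °C) should add to the lactone carbonyl of 10 to give the hemiketal ynoate F6. Benzyl alcohol with catalytic NaOBn in THF should then add in conjugate fashion, and the hemiketal hydroxyl should close onto the ester to give 14.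

3. Step 9. The seven‑membered ring closure by N‑alkylation may be slow, so that intermolecular alkylation or aminolysis of lactone D competes. Fallback (from 17, returning at 19): NaI in acetone should give the primary iodide F7, and AgBF4 in DMSO followed by Et3N (Kornblum oxidation) the aldehyde F8. TFA/CH2Cl2 should remove the Boc and tert‑butyl groups and let the amine condense with the aldehyde to the seven‑membered cyclic imine F9, which NaBH(OAc)3 should reduce in the same flask to 19.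

Further compounds
F1 | step 12 | N‑acyl N,O‑acetal: 23 with OCH3 on C9a in place of CO2H | CC[C@H]1[C@H]2[C@@H](CCCN(C(=O)[C@@H]3C[C@H](C)C(=O)O3)C2OC)O[C@@]12OC(=O)[C@H](C)[C@H]2O
F2 | step 12 | 9aS aldehyde: CH2CHO on C9a | CC[C@H]1[C@H]2[C@@H](CCCN(C(=O)[C@@H]3C[C@H](C)C(=O)O3)[C@H]2CC=O)O[C@@]12OC(=O)[C@H](C)[C@H]2O
F3 | step 12 | 9aS primary alcohol: CH2CH2OH on C9a | CC[C@H]1[C@H]2[C@@H](CCCN(C(=O)[C@@H]3C[C@H](C)C(=O)O3)[C@H]2CCO)O[C@@]12OC(=O)[C@H](C)[C@H]2O
F4 | step 12 | 9aS primary iodide: CH2CH2I on C9a | CC[C@H]1[C@H]2[C@@H](CCCN(C(=O)[C@@H]3C[C@H](C)C(=O)O3)[C@H]2CCI)O[C@@]12OC(=O)[C@H](C)[C@H]2O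
F5 | step 12 | 9aS phosphonium iodide: CH2CH2PPh3 on C9a | CC[C@H]1[C@H]2[C@@H](CCCN(C(=O)[C@@H]3C[C@H](C)C(=O)O3)[C@H]2CC[P+](c4ccccc4)(c4ccccc4)c4ccccc4)O[C@@]12OC(=O)[C@H](C)[C@H]2O.[I-]
F6 | step 6 | hemiketal ynoate: methyl 3‑[(2S)‑2‑hydroxyoxolan‑2‑yl]propiolate carrying the substituents of 10 | CC[C@H]1[C@H](C(NC(=O)OC(C)(C)C)C(=O)OC(C)(C)C)[C@@H](CCCCl)O[C@]1(O)C#CC(=O)OC
F7 | step 9 | primary iodide corresponding to 17 | CC[C@H]1[C@H](C(NC(=O)OC(C)(C)C)C(=O)OC(C)(C)C)[C@@H](CCCI)O[C@@]12OC(=O)[C@H](C)[C@H]2O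
F8 | step 9 | aldehyde corresponding to 17 (CH2CH2CHO on C8) | CC[C@H]1[C@H](C(NC(=O)OC(C)(C)C)C(=O)OC(C)(C)C)[C@@H](CCC=O)O[C@@]12OC(=O)[C@H](C)[C@H]2O
F9 | step 9 | seven‑membered cyclic imine acid (C5=N4) | CC[C@H]1[C@H]2[C@@H](CCC=NC2C(=O)O)O[C@@]12OC(=O)[C@H](C)[C@H]2O
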